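The ratio of product to intermediate that the second step would hold in elm is its equilibrium constant times the partner charged, 1.8.

| setting | cedar | elm | maple | oak |
|---|---|---|---|---|
| substrate | 2.0 mM | 2.0 mM | 2.0 mM | 2.0 mM (fed, over 1.00 min) |
| partner | 4.00 mM | 4.00 mM | 4.00 mM (fed, over 1.00 min) | 4.00 mM |
| remark | one stirred flow tank at steady state, fed with the mixture as stated, mean residence time 1.0 min | a closed flask charged with all of it at once and left for 1.0 min | all but partner at the start; partner goes in evenly over 1.00 min, the run ends at 1.0 min | all but substrate at the start; substrate goes in evenly over 1.00 min, the run ends at 1.0 min |
| time |  | 1.0 min | 1.0 min | 1.0 min |

    substrate → intermediate (k1 = 0.035 /s)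
    partner + intermediate ⇌ product (K2 = 450 /M, k2 = 9.3 /M/s)
    substrate ⇌ dormant form (K3 = 0.58, k3 = 0.042 /s)

1. order of the set-ups by the amount of product at the outlet or at the end, in percent of the substrate put in, highest first (cedar / elm / maple / oak)
2. amount of product at the outlet or at the end, in percent of the substrate put in, cedar
3. amount of product at the outlet or at the end, in percent of the substrate put in, elm
4. amount of product at the outlet or at the end, in percent of the substrate put in, maple
5. amount of product at the outlet or at the end, in percent of the substrate put in, oak

- the stated concentrations are those of everything mixed, before any reaction; amounts are the same in each set-up
- the feed brings no volume worth counting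
- run time (elm): 1.0 min

I follow one molecule up a ladder of times. In elm, substrate starts towards intermediate against dormant form at 0.83. That fork is not final, since the third step relaxes with a half-life of 0.101 min, shorter than the 0.33 min of the first step. So I count substrate and dormant form as one store. It drains at 1.33 /min, the first-step constant times substrate's share of the store, which gives a half-life of 0.522 min.

The second step sits between these rungs. With c(partner) held as charged, it is pseudo-first-order and relaxes at 3.47 /min, forward and back together. Its half-life of 0.200 min is shorter than the store's, so product trails the supply. Once that step has balanced, a molecule past the first step stands as product with chance 0.643, the pairing chance.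

I treat the store and the second step as two first-order stages in a row, scaled by the pairing chance. Elm gives 38.0%. In oak, substrate enters 0.500 min late on average, which gives 17.7%. Cedar, as two stages at steady state, gives 28.5%. Maple stops my reckoning, because its partner arrives over 1.00 min and c(partner) is not constant.

The forecast does not use my one store: it solves substrate and dormant form exactly, and then says “Product then follows one equation”. It gives elm > maple > cedar > oak, with cedar 27.2%, elm 35.7%, maple 29.8% and oak 18.6%. Its elm figure is lower than mine.

The simulation gives elm > maple > cedar > oak, with cedar 27.2%, elm 35.7%, maple 29.8% and oak 18.6%, so the forecast stands. The elm figure moves 5 points away from the forecast's with partner at 3.15 mM or 5.06 mM, the time and the substrate held. Elm's reading is 0.555 of its pairing chance. The neighbour is elm with 6.8 mM of partner. Its pairing chance is 0.754, higher than elm's, and it relaxes at 5.03 /min. The same reckoning gives 48.4%. That neighbour flask gives 46.8% of product, beside 26.5% of intermediate.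

The rate constants were chosen freely; the flask was simulated.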